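**Plan**
- Ring B has oxygen at C1' and C4' (para), a third oxygen at C6', and carbon at C2', C3' and C5'. A 4-alkenyl-4-oxycyclobutenone gives exactly this hexasubstituted hydroquinone pattern on ring expansion, with the two para oxygens already differentiated.
- Cuts, in retrosynthetic order: both CO2H groups back to CHO (ring A) and CH2OSi (ring B); the C3'–C4' bond of ring B back to a cyclobutenone; the C1'–C2' bond (alkenyllithium plus dione); the depside C(=O)–O bond (acylation of the resulting alkoxide); the C5'–CH3 bond (MeLi plus dibenzyl squarate).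
- Forward: ring A comes intact from methyl orsellinate as a 3-formyl aroyl chloride. The dione, an (E)-alkenyllithium and the aroyl chloride are joined in one flask, and ring B then forms by thermolysis.
- Finish: desilylation, MnO2, one chlorite oxidation that converts both aldehydes, and hydrogenolysis.
- Stereochemistry: the target is achiral. Only the E geometry of the alkenyl iodide matters (set by syn hydrozirconation); the carbinol stereocentre is racemic and is lost on aromatisation.

Key step: step 11

Remark on the chemistry: a 3-metallated but-2-enoate ester would equilibrate through its metal allenoate, and its Z form would lactonise onto the new alkoxide. The C3' carbon is therefore brought in as a silyl-protected CH2OH and oxidised after ring B exists. Cyclobutenone intermediates with a stereocentre are racemic, with one enantiomer drawn.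

**Step 1**
Reactants: 1 squaric acid
Product: 2 dibenzyl squarate, 3,4-bis(benzyloxy)cyclobut-3-ene-1,2-dione
Conditions: BnOH (excess), toluene, reflux, Dean–Stark
Reagents that add atoms: benzyl alcohol, OCc1ccccc1
Why: Squaric acid is a strong vinylogous acid that catalyses its own Fischer-type esterification, and azeotropic removal of water should drive it to the diester.

**Step 2**
Reactants: 2 dibenzyl squarate
Product: 5 3-(benzyloxy)-4-methylcyclobut-3-ene-1,2-dione, via lithium alkoxide 3 (not isolated), via trifluoroacetate 4 (not isolated)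
Conditions: MeLi, THF, −78 °C; (CF3CO)2O, −78 °C; aq. NH4Cl
Reagents that add atoms: methyllithium, [Li]C; water, O
Why: 1,2-Addition of MeLi to one carbonyl of the symmetrical squarate, then ionisation of the derived trifluoroacetate and hydrolysis of the benzyloxy-stabilised cation with loss of benzyl alcohol, is the standard squarate-to-alkylcyclobutenedione transposition.

**Step 3**
Reactants: 6 but-2-yn-1-ol
Product: 7 tert-butyl(but-2-yn-1-yloxy)dimethylsilane
Conditions: TBSCl, imidazole, CH2Cl2, 0 °C → rt
Reagents that add atoms: tert-butyldimethylsilyl chloride, CC(C)(C)[Si](C)(C)Cl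
Why: Imidazole-promoted silylation of a primary alcohol gives an ether that tolerates t-BuLi and thermolysis.

**Step 4**
Reactants: 7 tert-butyl(but-2-yn-1-yloxy)dimethylsilane
Product: 9 (E)-tert-butyl[(3-iodobut-2-en-1-yl)oxy]dimethylsilane, via alkenylzirconocene chloride 8 (not isolated)
Conditions: Cp2Zr(H)Cl (1.5 equiv), THF, rt; I2, 0 °C
Reagents that add atoms: iodine, II
Why: Hydrozirconation adds Zr–H syn and, with excess reagent, settles zirconium on the less hindered methyl-bearing carbon; iodinolysis with retention should then give the E iodide (iodine trans to CH2OTBS).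

**Step 5**
Reactants: 10 methyl orsellinate
Product: 11 methyl 2-hydroxy-4-methoxy-6-methylbenzoate
Conditions: MeI (1.1 equiv), K2CO3, acetone, reflux
Reagents that add atoms: iodomethane, CI
Why: In this Williamson etherification the 2-OH is hydrogen-bonded to the ester carbonyl and flanked by it, so the more acidic, unhindered 4-OH should be methylated selectively.

**Step 6**
Reactants: 11 methyl 2-hydroxy-4-methoxy-6-methylbenzoate
Product: 12 methyl 3-formyl-2-hydroxy-4-methoxy-6-methylbenzoate
Conditions: MgCl2, Et3N, (CH2O)n, MeCN, reflux; aq. HCl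
Reagents that add atoms: paraformaldehyde (as formaldehyde), C=O
Why: In the magnesium-mediated ortho-formylation (Casiraghi–Skattebøl) the chelated magnesium phenoxide delivers formaldehyde to C3, the only free position ortho to the phenol, and a second formaldehyde oxidises the benzylic alkoxide by hydride transfer.

**Step 7**
Reactants: 12 methyl 3-formyl-2-hydroxy-4-methoxy-6-methylbenzoate
Product: 13 methyl 2-(benzyloxy)-3-formyl-4-methoxy-6-methylbenzoate
Conditions: BnBr, K2CO3, DMF, 60 °C
Reagents that add atoms: benzyl bromide, BrCc1ccccc1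
Why: Williamson benzylation of the doubly chelated phenol should proceed in a dipolar aprotic solvent with warming, and no other acidic site is present.

**Step 8**
Reactants: 13 methyl 2-(benzyloxy)-3-formyl-4-methoxy-6-methylbenzoate
Product: 14 2-(benzyloxy)-3-formyl-4-methoxy-6-methylbenzoic acid
Conditions: LiOH·H2O, THF/MeOH/H2O, 60 °C; 1 M HCl
Reagents that add atoms: lithium hydroxide, [Li+].[OH-]
Why: Saponification of the ortho-alkoxy, ortho-methyl benzoate is slow but assisted by the meta formyl group, while the aldehyde (no α-hydrogen, two ortho alkoxy groups) should resist Cannizzaro disproportionation under mild hydroxide.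

**Step 9**
Reactants: 14 2-(benzyloxy)-3-formyl-4-methoxy-6-methylbenzoic acid
Product: 15 2-(benzyloxy)-3-formyl-4-methoxy-6-methylbenzoyl chloride
Conditions: (COCl)2, DMF (cat.), CH2Cl2, 0 °C → rt; evaporate, use crude
Reagents that add atoms: oxalyl chloride, O=C(Cl)C(=O)Cl
Why: Chloroiminium-catalysed acid chloride formation is mild enough for the aryl aldehyde, which sits meta to the acyl group and so cannot close to a pseudo-chloride.

**Step 10**
Reactants: 9 (E)-tert-butyl[(3-iodobut-2-en-1-yl)oxy]dimethylsilane; 5 3-(benzyloxy)-4-methylcyclobut-3-ene-1,2-dione; 15 2-(benzyloxy)-3-formyl-4-methoxy-6-methylbenzoyl chloride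
Product: 18 2-(benzyloxy)-1-[(E)-4-{[tert-butyl(dimethyl)silyl]oxy}but-2-en-2-yl]-3-methyl-4-oxocyclobut-2-en-1-yl 2-(benzyloxy)-3-formyl-4-methoxy-6-methylbenzoate (racemic), via alkenyllithium 16 (not isolated), via lithium alkoxide 17 (not isolated)
Conditions: 9, t-BuLi (2 equiv), Et2O, −78 °C; cannulate into 5 (slight excess), THF, −78 °C; then 15, THF, −78 → 0 °C
Reagents that add atoms: none
Why: Iodine–lithium exchange with retention gives a configurationally stable alkenyllithium (lithium trans to CH2OTBS, so no 1,4-silyl shift) that adds 1,2 to the ketone carbonyl next to the benzyloxy-bearing carbon (the other carbonyl is a vinylogous ester), and the tertiary lithium alkoxide is O-acylated in the same flask; the quaternary centre forms as a racemate.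

**Step 11**
Reactants: 18 the 4-aroyloxy-4-alkenylcyclobutenone from step 10
Product: 19 2-(benzyloxy)-5-({[tert-butyl(dimethyl)silyl]oxy}methyl)-4-hydroxy-3,6-dimethylphenyl 2-(benzyloxy)-3-formyl-4-methoxy-6-methylbenzoate (ring B: C1' O-aroyl, C2' Me, C3' CH2OTBS, C4' OH, C5' Me, C6' OBn)
Conditions: toluene (degassed, 0.01 M), 110 °C
Reagents that add atoms: none
Why: Heating cleaves the ring bond between the carbonyl carbon and the carbinol carbon by conrotatory 4π electrocyclic opening to a dienylketene; a thermal 6π electrocyclisation then joins the ketene carbon to the CH terminus of the butenyl group (the C4'–C3' bond), and the cyclohexa-2,4-dienone enolises to the phenol. This is the Moore rearrangement of a 4-alkenyl-4-oxycyclobutenone, here in its 4-acyloxy form. Ring B closes as a six-membered carbocycle by disrotatory 6π electrocyclisation. No stereocentre is created, and the racemic carbinol centre of 18 becomes the sp2 carbon C1'. The step needs torquoselectivity (oxygen outward, alkenyl inward): the acyloxy oxygen prefers outward rotation, opening to the unproductive rotamer is reversible, and the E side chain places hydrogen rather than CH2OTBS inside the triene terminus. Because the carbinol oxygen is already acylated, C1'–O emerges as the depside ester and only the ketene-derived C4'–OH is free.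

**Step 12**
Reactants: 19 the silyl-protected depside from step 11
Product: 20 2-(benzyloxy)-4-hydroxy-5-(hydroxymethyl)-3,6-dimethylphenyl 2-(benzyloxy)-3-formyl-4-methoxy-6-methylbenzoate
Conditions: HF·pyridine, THF/pyridine, 0 °C → rt
Reagents that add atoms: none
Why: Fluoride-driven cleavage of the primary silyl ether under pyridine-buffered conditions should leave the aryl ester, benzyl ethers and aldehyde untouched and avoid acid-induced quinone methide formation.

**Step 13**
Reactants: 20 the hydroxymethyl phenol from step 12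
Product: 21 2-(benzyloxy)-5-formyl-4-hydroxy-3,6-dimethylphenyl 2-(benzyloxy)-3-formyl-4-methoxy-6-methylbenzoate
Conditions: MnO2 (activated, excess), CH2Cl2, rt
Reagents that add atoms: none
Why: MnO2 oxidises benzylic alcohols selectively, and the o-hydroxybenzyl alcohol should stop at the hydrogen-bonded salicylaldehyde.

**Step 14**
Reactants: 21 the dialdehyde from step 13
Product: 22 2-(benzyloxy)-3-{[2-(benzyloxy)-5-carboxy-4-hydroxy-3,6-dimethylphenoxy]carbonyl}-6-methoxy-4-methylbenzoic acid (O,O'-dibenzyl hypothamnolic acid)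
Conditions: NaClO2, NaH2PO4, 2-methyl-2-butene (large excess), t-BuOH/THF/H2O, 0 °C → rt
Reagents that add atoms: sodium chlorite, [Na+].[O-]Cl=O
Why: The Pinnick oxidation converts both aryl aldehydes to acids at buffered pH that spares the depside; the alkene scavenges hypochlorous acid, and ring B has no free position to chlorinate.

**Step 15**
Reactants: 22 O,O'-dibenzyl hypothamnolic acid
Product: 23 hypothamnolic acid
Conditions: H2 (1 atm), Pd/C, EtOAc, rt
Reagents that add atoms: none
Why: Hydrogenolysis of the two aryl benzyl ethers is neutral, so the depside ester and the free acids survive and no other reducible group remains.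

**Compound list**
1 | squaric acid | OC1=C(O)C(=O)C1=O | starting material
2 | dibenzyl squarate, 3,4-bis(benzyloxy)cyclobut-3-ene-1,2-dione | O=C1C(=O)C(OCc2ccccc2)=C1OCc1ccccc1 | intermediate
3 | lithium 2,3-bis(benzyloxy)-1-methyl-4-oxocyclobut-2-en-1-olate (racemic, one enantiomer drawn) | [Li+].[O-][C@]1(C)C(OCc2ccccc2)=C(OCc2ccccc2)C1=O | intermediate (not isolated)
4 | 2,3-bis(benzyloxy)-1-methyl-4-oxocyclobut-2-en-1-yl trifluoroacetate (racemic, one enantiomer drawn) | O=C(O[C@]1(C)C(OCc2ccccc2)=C(OCc2ccccc2)C1=O)C(F)(F)F | intermediate (not isolated)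
5 | 3-(benzyloxy)-4-methylcyclobut-3-ene-1,2-dione | CC1=C(OCc2ccccc2)C(=O)C1=O | intermediate
6 | but-2-yn-1-ol | CC#CCO | starting material
7 | tert-butyl(but-2-yn-1-yloxy)dimethylsilane | CC#CCO[Si](C)(C)C(C)(C)C | intermediate
8 | chlorobis(cyclopentadienyl)[(E)-4-{[tert-butyl(dimethyl)silyl]oxy}but-2-en-2-yl]zirconium (Zr trans to CH2O) | C/C(=C\CO[Si](C)(C)C(C)(C)C)[Zr+2]Cl.c1cc[cH-]c1.c1cc[cH-]c1 | intermediate (not isolated)
9 | (E)-tert-butyl[(3-iodobut-2-en-1-yl)oxy]dimethylsilane (I trans to CH2O) | I/C(C)=C/CO[Si](C)(C)C(C)(C)C | intermediate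
10 | methyl orsellinate, methyl 2,4-dihydroxy-6-methylbenzoate | COC(=O)c1c(C)cc(O)cc1O | starting material
11 | methyl 2-hydroxy-4-methoxy-6-methylbenzoate | COC(=O)c1c(C)cc(OC)cc1O | intermediate
12 | methyl 3-formyl-2-hydroxy-4-methoxy-6-methylbenzoate | COC(=O)c1c(C)cc(OC)c(C=O)c1O | intermediate
13 | methyl 2-(benzyloxy)-3-formyl-4-methoxy-6-methylbenzoate | COC(=O)c1c(C)cc(OC)c(C=O)c1OCc1ccccc1 | intermediate
14 | 2-(benzyloxy)-3-formyl-4-methoxy-6-methylbenzoic acid | OC(=O)c1c(C)cc(OC)c(C=O)c1OCc1ccccc1 | intermediate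
15 | 2-(benzyloxy)-3-formyl-4-methoxy-6-methylbenzoyl chloride | ClC(=O)c1c(C)cc(OC)c(C=O)c1OCc1ccccc1 | intermediate
16 | (Z)-{4-[(tert-butyldimethylsilyl)oxy]but-2-en-2-yl}lithium (Li trans to CH2O; geometry of 9 retained, descriptor changes because C outranks Li) | [Li]/C(C)=C/CO[Si](C)(C)C(C)(C)C | intermediate (not isolated)
17 | lithium 2-(benzyloxy)-1-[(E)-4-{[tert-butyl(dimethyl)silyl]oxy}but-2-en-2-yl]-3-methyl-4-oxocyclobut-2-en-1-olate (racemic, one enantiomer drawn) | CC1=C(OCc2ccccc2)[C@]([O-])(/C(C)=C/CO[Si](C)(C)C(C)(C)C)C1=O.[Li+] | intermediate (not isolated)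
18 | 2-(benzyloxy)-1-[(E)-4-{[tert-butyl(dimethyl)silyl]oxy}but-2-en-2-yl]-3-methyl-4-oxocyclobut-2-en-1-yl 2-(benzyloxy)-3-formyl-4-methoxy-6-methylbenzoate (racemic, one enantiomer drawn) | CC1=C(OCc2ccccc2)[C@](OC(=O)c2c(C)cc(OC)c(C=O)c2OCc2ccccc2)(/C(C)=C/CO[Si](C)(C)C(C)(C)C)C1=O | intermediate (key-step precursor)
19 | 2-(benzyloxy)-5-({[tert-butyl(dimethyl)silyl]oxy}methyl)-4-hydroxy-3,6-dimethylphenyl 2-(benzyloxy)-3-formyl-4-methoxy-6-methylbenzoate | COc1cc(C)c(C(=O)Oc2c(C)c(CO[Si](C)(C)C(C)(C)C)c(O)c(C)c2OCc2ccccc2)c(OCc2ccccc2)c1C=O | intermediate (key-step product)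
20 | 2-(benzyloxy)-4-hydroxy-5-(hydroxymethyl)-3,6-dimethylphenyl 2-(benzyloxy)-3-formyl-4-methoxy-6-methylbenzoate | COc1cc(C)c(C(=O)Oc2c(C)c(CO)c(O)c(C)c2OCc2ccccc2)c(OCc2ccccc2)c1C=O | intermediate
21 | 2-(benzyloxy)-5-formyl-4-hydroxy-3,6-dimethylphenyl 2-(benzyloxy)-3-formyl-4-methoxy-6-methylbenzoate | COc1cc(C)c(C(=O)Oc2c(C)c(C=O)c(O)c(C)c2OCc2ccccc2)c(OCc2ccccc2)c1C=O | intermediate
22 | 2-(benzyloxy)-3-{[2-(benzyloxy)-5-carboxy-4-hydroxy-3,6-dimethylphenoxy]carbonyl}-6-methoxy-4-methylbenzoic acid | COc1cc(C)c(C(=O)Oc2c(C)c(C(=O)O)c(O)c(C)c2OCc2ccccc2)c(OCc2ccccc2)c1C(=O)O | intermediate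
23 | hypothamnolic acid | COc1cc(C)c(C(=O)Oc2c(C)c(C(=O)O)c(O)c(C)c2O)c(O)c1C(=O)O | target

**Step count**
Total: 15 steps. Longest linear sequence: 11 steps (10 → 23, steps 5–15).

**Steps most likely to fail**

Step 10. The crowded tertiary lithium alkoxide may be acylated only sluggishly by the doubly ortho-substituted aroyl chloride, or may fragment on warming before acylation is complete. The fallback makes the depside bond on the arene instead; it sets out from 9 and 5 (with 15 used later) and returns at 20. Alkoxide 17, generated as before, would be quenched with Me3SiCl to give 2-(benzyloxy)-1-[(E)-4-{[tert-butyl(dimethyl)silyl]oxy}but-2-en-2-yl]-3-methyl-1-(trimethylsilyloxy)cyclobut-2-en-4-one F1. Thermolysis in toluene should give the para-silyloxyphenol 3-(benzyloxy)-6-({[tert-butyl(dimethyl)silyl]oxy}methyl)-2,5-dimethyl-4-(trimethylsilyloxy)phenol F2. TBSCl/imidazole in DMF would cap C4'–OH to give the bis-TBS trimethylsilyl ether F3. K2CO3 in MeOH at 0 °C should remove only the aryl trimethylsilyl ether and free C1'–OH in the phenol F4. Its sodium phenoxide (NaH, THF) would be acylated with 15 to the bis-TBS depside F5, and HF·pyridine would remove both TBS groups to deliver 20.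

Step 11. On heating, the aroyloxy group may rotate inward to a significant extent and the ketene may be captured by the ester carbonyl, or a thermal acyl shift may precede ring opening. The fallback runs the ring expansion on the free carbinol; it sets out from 9 and 5 and returns at 20. Alkoxide 17 would be protonated (aq. NH4Cl) to the 4-hydroxycyclobutenone F6. Thermolysis in toluene under argon should give the hydroquinone 2-(benzyloxy)-5-({[tert-butyl(dimethyl)silyl]oxy}methyl)-3,6-dimethylbenzene-1,4-diol F7. HF·pyridine would give 2-(benzyloxy)-5-(hydroxymethyl)-3,6-dimethylbenzene-1,4-diol F8. 2,2-Dimethoxypropane with pyridinium p-toluenesulfonate would tie C4'–OH and the CH2OH group into 7-(benzyloxy)-2,2,5,8-tetramethyl-4H-1,3-benzodioxin-6-ol F9, leaving C1'–OH as the only free hydroxyl. Acylation with 15 (NaH, THF) would give the depside acetonide F10, and aqueous acetic acid in THF would open the acetonide to 20.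

Step 14. The free, electron-rich C4' phenol may be oxidised by chlorine dioxide or hypochlorous acid faster than the hindered aldehydes are converted. The fallback masks the phenol before the oxidation; it sets out from 21 and returns at 23. BnBr/K2CO3 in DMF would give the tri-O-benzyl dialdehyde 2,4-bis(benzyloxy)-5-formyl-3,6-dimethylphenyl 2-(benzyloxy)-3-formyl-4-methoxy-6-methylbenzoate F11. The same chlorite oxidation should then give the tri-O-benzyl diacid F12, and hydrogenolysis over Pd/C would remove all three benzyl ethers to give 23.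

**Further compounds**
F1 | step 10 | 2-(benzyloxy)-1-[(E)-4-{[tert-butyl(dimethyl)silyl]oxy}but-2-en-2-yl]-3-methyl-1-(trimethylsilyloxy)cyclobut-2-en-4-one (racemic, one enantiomer drawn) | CC1=C(OCc2ccccc2)[C@](O[Si](C)(C)C)(/C(C)=C/CO[Si](C)(C)C(C)(C)C)C1=O
F2 | step 10 | 3-(benzyloxy)-6-({[tert-butyl(dimethyl)silyl]oxy}methyl)-2,5-dimethyl-4-(trimethylsilyloxy)phenol | Cc1c(O)c(CO[Si](C)(C)C(C)(C)C)c(C)c(O[Si](C)(C)C)c1OCc1ccccc1
F3 | step 10 | [3-(benzyloxy)-4-{[tert-butyl(dimethyl)silyl]oxy}-5-({[tert-butyl(dimethyl)silyl]oxy}methyl)-2,6-dimethylphenoxy]trimethylsilane... written from the C1' oxygen: C1' OSiMe3, C4' OTBS, C3' CH2OTBS, C6' OBn | Cc1c(O[Si](C)(C)C(C)(C)C)c(CO[Si](C)(C)C(C)(C)C)c(C)c(O[Si](C)(C)C)c1OCc1ccccc1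
F4 | step 10 | 2-(benzyloxy)-4-{[tert-butyl(dimethyl)silyl]oxy}-5-({[tert-butyl(dimethyl)silyl]oxy}methyl)-3,6-dimethylphenol | Cc1c(O[Si](C)(C)C(C)(C)C)c(CO[Si](C)(C)C(C)(C)C)c(C)c(O)c1OCc1ccccc1
F5 | step 10 | 2-(benzyloxy)-4-{[tert-butyl(dimethyl)silyl]oxy}-5-({[tert-butyl(dimethyl)silyl]oxy}methyl)-3,6-dimethylphenyl 2-(benzyloxy)-3-formyl-4-methoxy-6-methylbenzoate | COc1cc(C)c(C(=O)Oc2c(C)c(CO[Si](C)(C)C(C)(C)C)c(O[Si](C)(C)C(C)(C)C)c(C)c2OCc2ccccc2)c(OCc2ccccc2)c1C=O
F6 | step 11 | 3-(benzyloxy)-4-[(E)-4-{[tert-butyl(dimethyl)silyl]oxy}but-2-en-2-yl]-4-hydroxy-2-methylcyclobut-2-en-1-one (racemic, one enantiomer drawn) | CC1=C(OCc2ccccc2)[C@](O)(/C(C)=C/CO[Si](C)(C)C(C)(C)C)C1=O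
F7 | step 11 | 2-(benzyloxy)-5-({[tert-butyl(dimethyl)silyl]oxy}methyl)-3,6-dimethylbenzene-1,4-diol | Cc1c(O)c(CO[Si](C)(C)C(C)(C)C)c(C)c(O)c1OCc1ccccc1
F8 | step 11 | 2-(benzyloxy)-5-(hydroxymethyl)-3,6-dimethylbenzene-1,4-diol | Cc1c(O)c(CO)c(C)c(O)c1OCc1ccccc1
F9 | step 11 | 7-(benzyloxy)-2,2,5,8-tetramethyl-4H-1,3-benzodioxin-6-ol | Cc1c2OC(C)(C)OCc2c(C)c(O)c1OCc1ccccc1
F10 | step 11 | 7-(benzyloxy)-2,2,5,8-tetramethyl-4H-1,3-benzodioxin-6-yl 2-(benzyloxy)-3-formyl-4-methoxy-6-methylbenzoate | COc1cc(C)c(C(=O)Oc2c(C)c3COC(C)(C)Oc3c(C)c2OCc2ccccc2)c(OCc2ccccc2)c1C=O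
F11 | step 14 | 2,4-bis(benzyloxy)-5-formyl-3,6-dimethylphenyl 2-(benzyloxy)-3-formyl-4-methoxy-6-methylbenzoate | COc1cc(C)c(C(=O)Oc2c(C)c(C=O)c(OCc3ccccc3)c(C)c2OCc2ccccc2)c(OCc2ccccc2)c1C=O
F12 | step 14 | 2-(benzyloxy)-3-{[2,4-bis(benzyloxy)-5-carboxy-3,6-dimethylphenoxy]carbonyl}-6-methoxy-4-methylbenzoic acid | COc1cc(C)c(C(=O)Oc2c(C)c(C(=O)O)c(OCc3ccccc3)c(C)c2OCc2ccccc2)c(OCc2ccccc2)c1C(=O)O
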